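The isomer of the product is the species to watch in this flask, whose 0.0500 M of protic impurity lies between those of the two earlier runs.

the same everywhere: starting material 0.10 M

|  | protic impurity | remark | time |
|---|---|---|---|
| Friday's | 0.034 M | run made earlier |  |
| Wednesday's | 0.075 M | run made earlier |  |
| flask | 0.0500 M |  | 15 d |

- Friday's (time / d: isomer of the product / %, target / %, starting material / %): 1.25: 13.1, 78.6, 5.7; 4.00: 15.9, 76.9, 4.3; 8.00: 18.9, 72.6, 3.4; 10.0: 17.5, 72.5, 4.3; 15.0: 18.9, 68.2, 2.1
- Wednesday's (time / d: isomer of the product / %, target / %, starting material / %): 1.25: 16.2, 77.5, 5.4; 2.50: 14.7, 74.1, 3.8; 4.00: 15.4, 73.2, 3.3; 8.00: 17.3, 69.1, 3.5; 15.0: 18.6, 62.2, 5.6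

(each reading ± 1 percentage point)

Wednesday's run carried about twice Friday's protic impurity, but at 15.0 d the isomer of the product read 18.9 % on Friday's run and 18.6 % on Wednesday's, with a scatter of 1 percentage point. Friday's had already read 18.9 % at 8.00 d. Target, by contrast, ended at 68.2 % on Friday's run and 62.2 % on Wednesday's. We read this as thermodynamic control of the isomer late on, after kinetic control early.

So we carry one quantity, the isomer ceiling, the c(isomer of the product) at which it stops gaining, taken as the mean of the two end readings times the charge: 18.8 mM. Target interpolated to this flask's impurity gives 65.9 %, so our end share is 22.2 %. The early end has no reading before 1.25 d, where the share stands at 14.3 % on Friday's run and 17.3 % on Wednesday's, and we would start between these.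

- share of isomer of the product in isomer of the product plus target at 2.0 min
- share of isomer of the product in isomer of the product plus target at 3.0 h
- share of isomer of the product in isomer of the product plus target at 15 d

- a reading or a percentage of target counts all its forms, free or not
- a reading of starting material is of its free form alone

The forecast gives 14.3 %, 14.8 % and 22.1 %, its start at the foot of our span, and warns that the “early values are extrapolations beyond any reading”.

The flask gives 12.6 %, 13.6 % and 20.9 %, each within the forecast's margin.

    starting material ⇌ target (K = 0.990, k = 9.70 × 10⁻⁵ s⁻¹)
    starting material ⇌ isomer of the product (K = 4.30, k = 1.40 × 10⁻⁵ s⁻¹)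
    crystals ⇌ target, rate k3*(cs3 - [target]) while solid is left; crystals form when [target] > cs3 (solubility = 4.20 mM, k = 0.00150 s⁻¹)
    starting material + protic impurity → quenched substrate (k = 3.10 × 10⁻⁵ M⁻¹ s⁻¹)
    starting material + target ⇌ idle adduct, settled at all times (K = 93.0 M⁻¹)

At the end this flask holds 17.8 % of the charge as isomer of the product against the 18.8 % of the ceiling read from the runs, beside target of 67.6 % of the charge in all its forms, with crystals at 61.7 % of the charge; the idle adduct hardly moves the share. For the neighbouring flask, the same but charged with 0.40 M of starting material, the ceiling taken as a concentration gives 4.70 % of that charge, and the neighbour holds 4.74 %. With the neighbour's target of 90.6 %, the ceiling gives a share of 4.93 %, and the neighbour stands at 4.97 %.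

The numbers in the tables were generated by integration with made-up constants; the scatter is artificial.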